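The rate constants stand for no real mixture; the result is computed.

If a run is to earn trust, two half-lives reckoned from the charged amounts should already say what it may give.

substrate 0.10 M (fed, over 1.0 h); capture agent 0.0300 M; time 2.5 d

    open intermediate → target (k1 = 0.022 min⁻¹)
    substrate + target → side product (k2 = 0.053 M⁻¹ min⁻¹)
    substrate → open intermediate (k3 = 0.017 min⁻¹)
    target ⇌ isomer of the product (K4 = 0.51, k4 = 0.036 min⁻¹)
    open intermediate + capture agent → trapped intermediate (k5 = 0.061 M⁻¹ min⁻¹)

- percentages count the substrate that a species holds: one side product counts as two
- the reaction counts as stopped when no species that holds the substrate changes by six tenths of a point or more over the second half of the time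
- run time (flask): 2.5 d

- the state of affairs at 2.5 d: stopped, and by what, or still going (all of the substrate has reacted / it is still moving / forward and back rates have come level)
- part of the substrate gone at 2.5 d
- the target standing at 2.5 d, as a percentage of the substrate charged
- the isomer of the product standing at 2.5 d, as a percentage of the substrate charged
- the side product standing at 2.5 d, as a percentage of the substrate charged

1. I asked what consumes substrate. It opens by itself, with half-life 40.8 min, or it attacks target. I treated that attack as pseudo-first-order with the whole charge standing as target, which gave a half-life of 131 min.

2. I set the remaining steps aside: the scheme shows none of them with substrate on its left. Target's forward isomerisation, at 0.32 h, is quicker than its attack by substrate, at 0.091 d. Trapping, at 0.26 d, is slower than closure of the open intermediate to target, at 0.53 h.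

3. Opening is short against 2.5 d, so I expected the substrate to be consumed by then.

4. Target cannot exceed the charge, so the ceiling share, the upper limit on the part of substrate lost by attack on target, is the opening half-life over the sum of both: 23.8 %. One side product holds two, so I committed only to a side product under 47.6 %.

5. The forecast said all of the substrate has reacted, with conversion 100 %, target 55 %, isomer of the product 28 % and side product 10.5 %, reasoning that “dosing keeps substrate and target from overlapping much”. My reckoning gives a bound, not that number.

6. The flask gave all of the substrate has reacted, with conversion 100 %, target 55.0 %, isomer of the product 28.1 % and side product 10.4 %. At 0.0491 d the flask used substrate 24 times as fast by opening as by attack, well above the 3.21 that the ceiling assumes. Counted as substrate lost by attack, one side product holding two, the side product in the flask read 0.218 of the ceiling share.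

7. For the neighbour charged with 0.40 M of substrate, the ceiling share is 55.5 %, and the same reading, with one side product again holding two, gives 24.2 % of side product. The computed neighbour holds 28.3 %.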